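**Plan**

Rings: A is the phenol-bearing benzo ring of the dibenzofuran (C1–C4), B its other benzo ring (C6–C9), C the guaiacol-type ring, D the para-phenylene.
Cuts, in order: the two aryl O–H bonds (as O–CH3); the central CH2–CH2 bond of the ring A–ring D bridge (to CH=CH, then to two CHO groups); the ring C–O–ring D ether bond; the CH2–CH2 bond of the ring B–ring C bridge (to a Wittig alkene); the furan C–O bond; the ring A–ring B biaryl bond.
Enabling feature: both carbons of the ring A–ring D bridge are benzylic, one on C1 of the dibenzofuran and one para to the ether oxygen on ring D, so each can be a formyl carbon and the two like-polarity carbons can be joined reductively.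
Forward: Suzuki biaryl, furan ring by fluoride displacement, ring C by Wittig olefination and hydrogenation, ring D by SNAr, dialdehyde, 18-membered ring by McMurry coupling, hydrogenation, demethylation.
Stereochemistry: the target has no stereocentre; both alkene geometries that arise on the way are erased by hydrogenation.

Key step: step 10

Remark: C1 of the dibenzofuran is carried as a methyl ester and C7 as the aldehyde, so no carbonyl protecting group is needed and the first hydrogenation meets neither an aldehyde nor a benzylic acetal. Compounds 1 and 7 are assumed to be purchasable (1 is the NBS bromination product of methyl 3,5-dimethoxybenzoate; 7 is the O-benzyl ether of isovanillyl alcohol).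

**Route**

Step 1
Reactants: 1 methyl 2-bromo-3,5-dimethoxybenzoate; 2 (2-fluoro-4-formylphenyl)boronic acid
Product: 3 methyl 2-(2-fluoro-4-formylphenyl)-3,5-dimethoxybenzoate
Conditions: Pd(OAc)2 (cat.), SPhos, K3PO4, toluene/H2O, 90 °C
Reagents that add atoms: none
Why: Suzuki–Miyaura coupling: the electron-rich biarylphosphine makes zerovalent palladium reactive enough to insert into the doubly ortho-substituted C–Br bond and to take up the aryl group of the boronate, while ester, aldehyde and C–F bond are spectators.

Step 2
Reactants: 3 methyl 2-(2-fluoro-4-formylphenyl)-3,5-dimethoxybenzoate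
Product: 4 methyl 2-(2-fluoro-4-formylphenyl)-3,5-dihydroxybenzoate
Conditions: BBr3, CH2Cl2, −78 °C to 0 °C; aqueous work-up
Reagents that add atoms: none
Why: Lewis-acid ether cleavage: BBr3 coordinates each methoxy oxygen and bromide removes the methyl group by SN2, the aldehyde returning on hydrolysis and the methyl ester reacting far more slowly at this temperature.

Step 3
Reactants: 4 methyl 2-(2-fluoro-4-formylphenyl)-3,5-dihydroxybenzoate
Product: 6 methyl 7-formyl-3-methoxydibenzofuran-1-carboxylate, via dibenzofuran-3-ol 5 (not isolated)
Conditions: K2CO3, DMF, 120 °C; then MeI, 25 °C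
Reagents that add atoms: iodomethane, SMILES CI
Why: Intramolecular nucleophilic aromatic substitution followed by Williamson methylation: only the phenoxide ortho to the biaryl bond can reach the C–F carbon, which it attacks to close the five-membered furan ring (fluoride being the best leaving group for addition–elimination and the formyl group lowering the electron density of that ring), and the remaining phenoxide is then methylated.

Step 4
Reactants: 7 3-benzyloxy-4-methoxybenzyl alcohol
Product: 8 (3-benzyloxy-4-methoxybenzyl)triphenylphosphonium bromide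
Conditions: PPh3·HBr, MeCN, reflux
Reagents that add atoms: triphenylphosphine hydrobromide, SMILES [Br-].c1ccc(cc1)[PH+](c1ccccc1)c1ccccc1
Why: Phosphonium salt formation: HBr turns the electron-rich benzylic alcohol into the benzylic bromide, which PPh3 displaces at once, the aryl benzyl ether being stable to these conditions.

Step 5
Reactants: 6 methyl 7-formyl-3-methoxydibenzofuran-1-carboxylate; 8 (3-benzyloxy-4-methoxybenzyl)triphenylphosphonium bromide
Product: 9 methyl 7-[2-(3-benzyloxy-4-methoxyphenyl)ethenyl]-3-methoxydibenzofuran-1-carboxylate (E/Z mixture expected)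
Conditions: K2CO3, 18-crown-6 (cat.), CH2Cl2, reflux
Reagents that add atoms: none
Why: Wittig olefination: the semistabilised benzylic ylide, formed under solid–liquid phase-transfer conditions, adds to the unhindered C7 aldehyde while the hindered C1 ester is left alone, and the alkene geometry does not matter because step 6 removes it.

Step 6
Reactants: 9 methyl 7-[2-(3-benzyloxy-4-methoxyphenyl)ethenyl]-3-methoxydibenzofuran-1-carboxylate
Product: 10 methyl 7-[2-(3-hydroxy-4-methoxyphenyl)ethyl]-3-methoxydibenzofuran-1-carboxylate
Conditions: H2 (1 atm), 10% Pd/C, EtOAc/MeOH, 25 °C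
Reagents that add atoms: none
Why: Heterogeneous catalytic hydrogenation and hydrogenolysis: the stilbene double bond is saturated and the benzyl aryl ether is cleaved in the same operation, which uncovers the ring C phenol without touching the ester, the methyl ethers or the dibenzofuran.

Step 7
Reactants: 10 methyl 7-[2-(3-hydroxy-4-methoxyphenyl)ethyl]-3-methoxydibenzofuran-1-carboxylate; 11 4-fluorobenzaldehyde
Product: 12 methyl 7-{2-[3-(4-formylphenoxy)-4-methoxyphenyl]ethyl}-3-methoxydibenzofuran-1-carboxylate
Conditions: K2CO3, DMF, 130 °C
Reagents that add atoms: none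
Why: Nucleophilic aromatic substitution: the phenoxide adds to the fluoroarene para to the formyl group, which stabilises the anionic adduct, and loss of fluoride gives the diaryl ether, the hindered methyl ester being inert to carbonate in dry DMF.

Step 8
Reactants: 12 methyl 7-{2-[3-(4-formylphenoxy)-4-methoxyphenyl]ethyl}-3-methoxydibenzofuran-1-carboxylate
Product: 13 [7-(2-{3-[4-(hydroxymethyl)phenoxy]-4-methoxyphenyl}ethyl)-3-methoxydibenzofuran-1-yl]methanol
Conditions: LiAlH4, THF, 0 °C to 25 °C; aqueous work-up
Reagents that add atoms: none
Why: Hydride reduction: LiAlH4 takes the C1 ester and the ring D aldehyde to primary benzylic alcohols, which puts both bridge carbons at one oxidation level without any need to tell them apart.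

Step 9
Reactants: 13 [7-(2-{3-[4-(hydroxymethyl)phenoxy]-4-methoxyphenyl}ethyl)-3-methoxydibenzofuran-1-yl]methanol
Product: 14 7-{2-[3-(4-formylphenoxy)-4-methoxyphenyl]ethyl}-3-methoxydibenzofuran-1-carbaldehyde
Conditions: MnO2 (activated, excess), CH2Cl2, 25 °C
Reagents that add atoms: none
Why: Benzylic oxidation with MnO2: both alcohols are benzylic and are oxidised on the oxide surface to the aldehydes with no onward oxidation to acids.

Step 10
Reactants: 14 7-{2-[3-(4-formylphenoxy)-4-methoxyphenyl]ethyl}-3-methoxydibenzofuran-1-carbaldehyde
Product: 16 di-O-methyl-didehydroasterelin A (macrocyclic stilbene; Z drawn), via titanium pinacolate 15 (not isolated)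
Conditions: TiCl4, Zn, pyridine, THF, reflux; then 14 in THF by syringe pump over 24 h (about 2 mM final), reflux; aqueous K2CO3 work-up
Reagents that add atoms: none
Why: McMurry coupling: low-valent titanium made from TiCl4 and Zn transfers one electron to each aldehyde, the two titanium-bound ketyl radicals combine to the pinacolate 15, and a second two-electron deoxygenation on titanium at reflux removes both oxygens as titanium oxide species and leaves the C=C bond. The closest known reaction type is the intramolecular McMurry coupling of dialdehydes to macrocyclic stilbenes in bis(bibenzyl) cyclophanes. The one ring that closes is the 18-membered macrocycle, formed by head-to-head union of the formyl carbon on C1 of ring A with the formyl carbon on ring D, that is by C–C bond formation between two like-polarity carbons at the open ends of the chain. No stereocentre remains: the two carbinol centres of 15 vanish on deoxygenation and the alkene geometry (not controlled, either isomer serves) is removed in step 11. The step needs ring closure to outrun intermolecular coupling and needs reduction to be confined to the carbonyl groups; the first is secured by slow addition into a large excess of reagent together with the rigid dibenzofuran and the bent diaryl ether oxygen, which fold the ring D aldehyde back towards C1, and the second by the inertness of methyl aryl ethers, the diaryl ether and the dibenzofuran towards low-valent titanium.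

Step 11
Reactants: 16 di-O-methyl-didehydroasterelin A
Product: 17 di-O-methylasterelin A
Conditions: H2 (1 atm), 10% Pd/C, EtOAc, 25 °C
Reagents that add atoms: none
Why: Catalytic hydrogenation: syn addition of hydrogen to the disubstituted stilbene gives the CH2–CH2 bridge from either alkene isomer, the aryl ethers being inert.

Step 12
Reactants: 17 di-O-methylasterelin A
Product: 18 asterelin A
Conditions: BBr3, CH2Cl2, −78 °C to 25 °C; aqueous work-up
Reagents that add atoms: none
Why: BBr3 demethylation: the two methyl aryl ethers are cleaved by SN2 attack of bromide on the boron-complexed O–CH3 groups, whereas the diaryl ether and the dibenzofuran C–O bonds offer no sp3 carbon and survive.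

**Compound list**

1 | methyl 2-bromo-3,5-dimethoxybenzoate | COC(=O)c1cc(OC)cc(OC)c1Br | starting material
2 | (2-fluoro-4-formylphenyl)boronic acid | O=Cc1ccc(B(O)O)c(F)c1 | starting material
3 | methyl 2-(2-fluoro-4-formylphenyl)-3,5-dimethoxybenzoate | COC(=O)c1cc(OC)cc(OC)c1-c1ccc(C=O)cc1F | intermediate
4 | methyl 2-(2-fluoro-4-formylphenyl)-3,5-dihydroxybenzoate | COC(=O)c1cc(O)cc(O)c1-c1ccc(C=O)cc1F | intermediate
5 | methyl 7-formyl-3-hydroxydibenzofuran-1-carboxylate (present as its potassium phenoxide, not isolated) | COC(=O)c1cc(O)cc2oc3cc(C=O)ccc3c12 | intermediate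
6 | methyl 7-formyl-3-methoxydibenzofuran-1-carboxylate | COC(=O)c1cc(OC)cc2oc3cc(C=O)ccc3c12 | intermediate
7 | 3-benzyloxy-4-methoxybenzyl alcohol | COc1ccc(CO)cc1OCc1ccccc1 | starting material
8 | (3-benzyloxy-4-methoxybenzyl)triphenylphosphonium bromide | [Br-].COc1ccc(C[P+](c2ccccc2)(c2ccccc2)c2ccccc2)cc1OCc1ccccc1 | intermediate
9 | methyl 7-[2-(3-benzyloxy-4-methoxyphenyl)ethenyl]-3-methoxydibenzofuran-1-carboxylate (alkene geometry not fixed) | COC(=O)c1cc(OC)cc2oc3cc(C=Cc4ccc(OC)c(OCc5ccccc5)c4)ccc3c12 | intermediate
10 | methyl 7-[2-(3-hydroxy-4-methoxyphenyl)ethyl]-3-methoxydibenzofuran-1-carboxylate | COC(=O)c1cc(OC)cc2oc3cc(CCc4ccc(OC)c(O)c4)ccc3c12 | intermediate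
11 | 4-fluorobenzaldehyde | O=Cc1ccc(F)cc1 | starting material
12 | methyl 7-{2-[3-(4-formylphenoxy)-4-methoxyphenyl]ethyl}-3-methoxydibenzofuran-1-carboxylate | COC(=O)c1cc(OC)cc2oc3cc(CCc4ccc(OC)c(Oc5ccc(C=O)cc5)c4)ccc3c12 | intermediate
13 | [7-(2-{3-[4-(hydroxymethyl)phenoxy]-4-methoxyphenyl}ethyl)-3-methoxydibenzofuran-1-yl]methanol | OCc1cc(OC)cc2oc3cc(CCc4ccc(OC)c(Oc5ccc(CO)cc5)c4)ccc3c12 | intermediate
14 | 7-{2-[3-(4-formylphenoxy)-4-methoxyphenyl]ethyl}-3-methoxydibenzofuran-1-carbaldehyde | O=Cc1cc(OC)cc2oc3cc(CCc4ccc(OC)c(Oc5ccc(C=O)cc5)c4)ccc3c12 | intermediate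
15 | macrocyclic titanium pinacolate, drawn as the dichlorotitanium 1,2-diolate of the two bridge carbons (tetravalent titanium; carbinol configurations not controlled; not isolated) | COc1cc2c3c(c1)oc1cc(ccc13)CCc1ccc(OC)c(c1)Oc1ccc(cc1)C4O[Ti](Cl)(Cl)OC42 | intermediate
16 | di-O-methyl-didehydroasterelin A: 18-membered ring in which CH=CH joins C1 of the 3-methoxydibenzofuran to the para carbon of ring D, ring D is bound through oxygen to C3 of the 4-methoxyphenyl ring C, and C1 of ring C carries the CH2CH2 bridge to C7 of the dibenzofuran (Z drawn) | COc1cc2c3c(c1)oc1cc(ccc13)CCc1ccc(OC)c(c1)Oc1ccc(cc1)/C=C\2 | intermediate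
17 | di-O-methylasterelin A (the same macrocycle with a CH2–CH2 bridge between ring A and ring D) | COc1cc2c3c(c1)oc1cc(ccc13)CCc1ccc(OC)c(c1)Oc1ccc(cc1)CC2 | intermediate
18 | asterelin A | Oc1cc2c3c(c1)oc1cc(ccc13)CCc1ccc(O)c(c1)Oc1ccc(cc1)CC2 | target

**Totals and risks**

Total step count: 12. Longest linear sequence: 11 steps (steps 1–3 and 5–12, from 1).

Steps most likely to fail:

1. Step 10. Intermolecular ketyl coupling to dimers and oligomers may outpace closure of the 18-membered ring, or the hindered C1 aldehyde may stop at the pinacol or be reduced to the carbinol. The fallback forms the same C=C bond by an intramolecular Wittig olefination and sets out from 10. LiAlH4 in THF should reduce the ester to [7-[2-(3-hydroxy-4-methoxyphenyl)ethyl]-3-methoxydibenzofuran-1-yl]methanol F1. K2CO3 and 11 in DMF should then arylate only the phenoxide, not the neutral benzylic alcohol, giving 4-[5-(2-{1-(hydroxymethyl)-3-methoxydibenzofuran-7-yl}ethyl)-2-methoxyphenoxy]benzaldehyde F2. PPh3·HBr in refluxing MeCN should convert the benzylic alcohol into [(7-{2-[3-(4-formylphenoxy)-4-methoxyphenyl]ethyl}-3-methoxydibenzofuran-1-yl)methyl]triphenylphosphonium bromide F3. Slow addition of F3 to NaOMe in CH2Cl2/MeOH at high dilution should close the ring, and the fallback comes back to the route at 16.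

2. Step 3. The formyl group is meta to fluorine and activates only inductively, so fluoride displacement may be slow enough for base-induced degradation of the aldehyde to compete at the temperature required. The fallback replaces addition–elimination by a palladium-catalysed C–O coupling and sets out from 1. Coupling of 1 with (2-chloro-4-formylphenyl)boronic acid (Pd(PPh3)4, Na2CO3, DME/H2O, a catalyst that leaves the C–Cl bond alone) should give methyl 2-(2-chloro-4-formylphenyl)-3,5-dimethoxybenzoate F4. BBr3 as in step 2 should give methyl 2-(2-chloro-4-formylphenyl)-3,5-dihydroxybenzoate F5. Pd(OAc)2, tBuXPhos and K3PO4 in toluene at 100 °C should then close the furan ring by oxidative addition into the C–Cl bond and C–O reductive elimination to give 5. Methylation with MeI and K2CO3 brings the fallback back to the route at 6.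

3. Step 1. Protodeboronation of the ortho-fluoro boronic acid may outrun transmetalation onto the hindered arylpalladium bromide. The fallback exchanges the roles of the two partners and sets out from 1. Miyaura borylation (bis(pinacolato)diboron, PdCl2(dppf), KOAc, dioxane, 90 °C) should give methyl 3,5-dimethoxy-2-(4,4,5,5-tetramethyl-1,3,2-dioxaborolan-2-yl)benzoate F6. Coupling of F6 with the electron-poor, quickly inserting 4-bromo-3-fluorobenzaldehyde (PdCl2(dppf), K3PO4, dioxane/H2O) brings the fallback back to the route at 3.

**Further compounds**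

F1 | step 10 | [7-[2-(3-hydroxy-4-methoxyphenyl)ethyl]-3-methoxydibenzofuran-1-yl]methanol | OCc1cc(OC)cc2oc3cc(CCc4ccc(OC)c(O)c4)ccc3c12
F2 | step 10 | 4-[5-(2-{1-(hydroxymethyl)-3-methoxydibenzofuran-7-yl}ethyl)-2-methoxyphenoxy]benzaldehyde | OCc1cc(OC)cc2oc3cc(CCc4ccc(OC)c(Oc5ccc(C=O)cc5)c4)ccc3c12
F3 | step 10 | [(7-{2-[3-(4-formylphenoxy)-4-methoxyphenyl]ethyl}-3-methoxydibenzofuran-1-yl)methyl]triphenylphosphonium bromide | [Br-].O=Cc1ccc(Oc2cc(CCc3ccc4c(c3)oc3cc(OC)cc(C[P+](c5ccccc5)(c5ccccc5)c5ccccc5)c34)ccc2OC)cc1
F4 | step 3 | methyl 2-(2-chloro-4-formylphenyl)-3,5-dimethoxybenzoate | COC(=O)c1cc(OC)cc(OC)c1-c1ccc(C=O)cc1Cl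
F5 | step 3 | methyl 2-(2-chloro-4-formylphenyl)-3,5-dihydroxybenzoate | COC(=O)c1cc(O)cc(O)c1-c1ccc(C=O)cc1Cl
F6 | step 1 | methyl 3,5-dimethoxy-2-(4,4,5,5-tetramethyl-1,3,2-dioxaborolan-2-yl)benzoate | COC(=O)c1cc(OC)cc(OC)c1B1OC(C)(C)C(C)(C)O1
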